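The data are simulated from invented constants, noise included.

Target at 30.0 h stood at 24.4 % in birch and 31.6 % in elm, so your hunch that more free base pulls more electrophile through looked sound, and I put numbers on it for the new flasks.

all flasks: electrophile 45 mM

|  | free base | protonated nucleophile | protic impurity | remark | time |
|---|---|---|---|---|---|
| birch | 7 mM | 90 mM | 9 mM | run made earlier |  |
| elm | 36 mM | 90 mM | 9 mM | run made earlier |  |
| noon | 54.0 mM | 90.0 mM | 9.00 mM |  | 30 h |
| dusk | 14.0 mM | 90.0 mM | 9.00 mM |  | 30 h |
| midnight | 27.0 mM | 90.0 mM | 9.00 mM |  | 30 h |

| run | time / h | electrophile / % | target / % |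
|---|---|---|---|
| birch | 2.00 | 88.5 | 8.5 |
| birch | 6.00 | 76.5 | 14.2 |
| birch | 10.0 | 68.6 | 18.3 |
| birch | 15.0 | 59.4 | 20.7 |
| birch | 25.0 | 48.0 | 24.1 |
| birch | 30.0 | 44.1 | 24.4 |
| elm | 2.00 | 88.9 | 6.8 |
| elm | 6.00 | 75.6 | 14.7 |
| elm | 10.0 | 65.1 | 20.7 |
| elm | 15.0 | 55.2 | 24.1 |
| elm | 25.0 | 40.0 | 29.8 |
| elm | 30.0 | 35.4 | 31.6 |

(scatter of a reading: 0.5 percentage points)

- a species is counted by the electrophile in it: one side product counts as two
- steps thought possible: electrophile + nucleophile -> acid set free + target; nucleophile + acid set free <-> protonated nucleophile; acid set free + free base <-> salt of the base; electrophile + target -> side product; electrophile + protic impurity -> quenched substrate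

- part of the electrophile that has reacted at the end, noon
- part of the electrophile that has reacted at the end, dusk
- part of the electrophile that has reacted at the end, midnight
- what raising the concentration of free base from its lowest to its highest value here does to the part of the electrophile that has reacted (changes below 5 percentage points count as none) (no change / it rises / it falls)

Each step that takes electrophile was written one way, so I expected it to keep falling towards nil and asked how fast. Birch and elm stood 0.9 percentage points apart at 6.00 h, so I started every flask from their mean, 76.0 % left. After that I read a pace, the hourly fall in the natural logarithm of the electrophile left, averaged from 6.00 h to 30.0 h, which came to 0.0230 h⁻¹ in birch and 0.0316 h⁻¹ in elm. It was an average and no constant, since the readings of birch showed 0.0288 h⁻¹ between 10.0 h and 15.0 h but 0.0169 h⁻¹ between 25.0 h and 30.0 h. Two runs give a line and no curve, so I assumed pace ran straight with the free base charged, and by 30 h that gave me 58.3 % reacted for dusk, 62.0 % for midnight and 68.7 % for noon, though noon's charge lay beyond elm's, so that last figure was an extrapolation.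

The forecast gave 60 % for dusk, 64.3 % for midnight and 65.5 % for noon, and its answer on the trend was it rises, “a modest rise that saturates”, and so it parted from my straight line at noon.

The flasks gave 58.4 % for dusk, 62.1 % for midnight and 69.4 % for noon, a change of 11 points: it rises.

    electrophile + nucleophile → acid set free + target (k = 0.310 M⁻¹ min⁻¹)
    nucleophile + acid set free ⇌ protonated nucleophile, settled at all times (K = 6200 M⁻¹)
    acid set free + free base ⇌ salt of the base (K = 41000 M⁻¹, k = 0.0580 M⁻¹ min⁻¹)
    electrophile + target → side product (k = 0.00930 M⁻¹ min⁻¹)
    electrophile + protic impurity → quenched substrate (k = 0.0290 M⁻¹ min⁻¹)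

Read back from my start, dusk's result is a pace of 0.0251 h⁻¹, and my line had put dusk at 0.0250 h⁻¹. The neighbour of dusk charged with 56 mM of free base sits on that line at a pace of 0.0376 h⁻¹, which gave me 69.2 % reacted. That flask reached 69.9 %, ending with 30.1 % of the electrophile unreacted, 18.6 % in side product and 36.7 % in target, the largest share.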